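The constants used here come from no measurement; the result is computed.

A charge of 0.018 M of starting material with 2.00 equiv of reagent and 1 mol% of catalyst leaves one decision for the next run: give the flask more time, or more reagent.

starting material 0.018 M (fed, over 2.0 h); reagent 2.00 equiv; catalyst 1 mol%; time 25 h

    starting material + reagent + catalyst ⇌ target + catalyst, rate k1*[starting material]*[reagent]*[catalyst] forward; the back reaction follows from the equilibrium constant (K1 = 20 M⁻¹, k1 = 3.14 M⁻² s⁻¹)
    reagent → decomposition product (k2 = 2.17 × 10⁻⁸ s⁻¹)

- which holds at 25 h: what has brought the reaction to rest, or that it has not come to rest (forward and back rates have come level / it is still moving / the reagent has run out first / all of the starting material has reacted)
- part of the starting material gone at 25 h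
- the target standing at 25 h, as a percentage of the starting material charged

- the reaction counts as stopped when no species that holds the starting material changes by six tenths of a point or more over the second half of the time
- run time (flask): 25 h

In this flask it pays to follow what is left and not what is made. The catalyst stands on both sides of the reversible step and drops out of the balance, and the half-life of the reagent by decomposition, 370 d, is far longer than the run, so the reckoning by hand sets that decomposition aside. At balance, c(target)/c(starting material) equals 20 M⁻¹ times c(reagent), so a fraction f left obeys f = one over (one plus that product). c(reagent) in turn is the charge of starting material times the sum of f and the equivalents above one. Solved as a quadratic, this gives 63.0%, the balance fraction left: the share of the charged starting material standing unreacted when forward and back rates are level.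

The way there has a relaxation time: one over the forward rate constant times c(catalyst) times the sum of c(starting material), c(reagent) and the reciprocal of the equilibrium constant, all at balance, which comes to 5.42 h. Counted from the middle of the feed, this estimate leaves the flask at 25 h with 0.44 percentage points still to go, which makes 36.5% gone and 36.5% target. Its estimated drift over the second half is 4 points against the 0.6 points of the test, so it still counts as moving. Time has little left to give, so the next run should carry more reagent, which enlarges c(reagent) in the denominator of f.

The forecast gives it is still moving, with 36.5% gone and 36.5% target: “by the stated test the reaction counts as still moving”. The simulation gives it is still moving, 36.5% gone and 36.5% target, with a largest change of 3.8 points over the second half and starting material at 63.5% of its charge, close to the balance fraction left of 63.0%.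

The flask stops short because of the return of target to starting material and reagent: with that return struck out, conversion reads 73.8% against 36.5%. A run ten times as long makes no difference to conversion. Put into the same balance, 8.00 equiv of reagent gives a fraction left of 27.6%, and the neighbour flask with that charge ends with 27.7% of its starting material.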